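Locants: O1, C2, C3, C4 and rings A and B as in a flavanone. Ca is the benzylic CH on ring D, Cb the quaternary C–O carbon bearing ring E, Cc the acetal CH. Prenyl = 3-methylbut-2-en-1-yl, TBS = tert-butyldimethylsilyl, MOM = methoxymethyl.

## The problem

Compound 28 (CNP0152008.3, C45H44O9) is a flavanone whose C2 is a ketal carbon: besides O1 and ring B it carries an ether oxygen belonging to an oxolane built on the C2–C3 bond. The other two oxolane carbons, Ca and Cb, are shared with a chromane (ring D) and, through the acetal carbon Cc, with a 2,3-dihydrobenzofuran (ring E). Six rings and five contiguous stereocentres (C2, C3, Ca, Cb, Cc; C2 and Cb fully substituted) are therefore packed around one five-membered ring. Three centres are exchangeable (C2 is a ketal, Cc an acetal, C3 lies alpha to the C4 ketone) and each is tied to a neighbour by a cis ring fusion. Only Ca and Cb are fixed, so they must be set absolutely; they then dictate Cc directly and C2/C3 by equilibration. The periphery is fragile: three prenyl groups sit ortho to phenols (acid closes them to chromans, oxidants and hydrogenation attack the alkenes), four phenols are free, and the C3–H invites elimination across C2–C3 under acid or base. The feature that opens a short route is the substitution of Cb, which carries an oxygen and ring E and is bonded to Cc. At the carboxyl level of Cc it is C3 of a 3-hydroxybenzofuran-2(3H)-one, acidic because deprotonation gives an aromatic 2-oxidobenzofuran. Seen from Cb, Ca and C2 are the beta-carbon and one carbonyl carbon of the ring D arylidene derivative of the rings A/B 1,3-diketone, and the Cb oxygen only has to meet C2 as a hemiketal.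

## Retrosynthesis

**Ketal and acetal C–O bonds.** The first cut removes O1–C2 and the ring D oxygen–Cc bond of 28. These are the only bonds of the cage that form reversibly under mild acid. Cutting them, rather than the oxolane O–C2 bond (which leads back to a flavone), turns the hexacycle into the monocyclic oxolane 27, a hexaphenol with a hemiketal at C2 and a lactol at Cc. Forward, a weak acid and a drying agent must close a chromanone and a pyran ring. Geometry allows only cis fusion, so the only demand is chemoselectivity towards the prenylphenols.

**Protecting groups and oxidation level.** 27 is the desilylation product of hexasilyl ether 26, and the lactol of 26 is the half-reduced aryl lactone of 25. Moving Cc from the carboxyl to the aldehyde level is the price paid for making Cb acidic. The forward reduction has to take the lactone and leave the C4 ketone.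

**Key cut.** In 25 the Ca–Cb bond and the oxolane O–C2 bond are cut together, giving hydroxy-lactone 10 and arylidene diketone 23. A cut at C3–Ca would still leave Cb to be made separately as a quaternary carbinol, and a cut at Cb–Cc is a C–H functionalisation (see below). The chosen cut severs the bond between the only two non-exchangeable stereocentres and leaves every other stereocentre on an exchangeable position. Neither fragment has a lasting stereocentre: 23 is achiral and 10 is a racemate whose stereocentre vanishes on enolisation. Each holds about half of the carbon atoms. The forward step must create Ca and the quaternary Cb with absolute and relative control and close the oxolane on the ring B carbonyl.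

**Arylidene diketone.** 23 is cut at the C3=Ca double bond (Knoevenagel) into 1,3-diketone 20 and aldehyde 22, the bis-silyl ether of commercial 21. No alternative is shorter; the forward condensation must cope with an electron-rich aldehyde.

**1,3-Diketone.** 20 is cut at C2–C3 into methyl ketone 14 and an acyl donor, silyl ester 18 (acid chloride 19 in the flask). A crossed Claisen condensation is preferred to a Baker–Venkataraman migration, which would free the ring A ortho-phenol and cost extra steps to re-protect. 14 comes from 11 by C-prenylation with 12 (giving 13) and silylation. 18 comes from 15 by ortho-prenylation with 3 (giving 16), saponification (17) and silylation.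

**Hydroxy-lactone.** 10 is cut at the aryl–Cb bond and the lactone C–O bond. Hydroxyalkylation of 2-prenylresorcinol 6 with glyoxylic acid 7 gives mandelic acid 8, which lactonises to 9 and is silylated to 10. 6 comes from resorcinol 1 through bis-MOM ether 2, aryllithium 4 and prenylated ether 5. Position 4 of 6 is the only activated free site, so regiochemistry is not at issue.

## Roads not taken

**Alternative 1:** The cut removes the ring D oxygen–Cc bond, the oxolane O–C2 bond and the Cb–O bond, the last supplied by an oxidant. The precursor A1 is a flavone carrying a (benzofuran-3-yl)(2-hydroxyaryl)methyl group at C3. Dimethyldioxirane epoxidises the benzofuran C2=C3 bond, the ring D phenol opens the epoxide at Cc, and the freed Cb alkoxide adds to flavone C2 to give hexacycle A2.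
- Merits: every carbon is at its final oxidation level, so no hydride has to discriminate a lactone from the C4 ketone. Two rings close in one step, and one stereocentre (Ca) relays to four.
- Weak points: the dioxirane cannot coexist with prenyl alkenes. A1 and A2 therefore carry three bromine placeholders, and three prenyl groups must be cross-coupled onto a hindered, acid- and base-labile hexacycle before desilylation. The benzofuran epoxide can rearrange or open to a quinone methide before the phenol arrives. Facial selectivity rests on one benzylic centre that itself needs an asymmetric synthesis. The alkoxide addition to C2 must overcome the aromatic stabilisation of the pyrone.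
- Comparison: this road is better in redox economy and in rings formed in the key step. The chosen plan sets against it that the prenyl groups are carried from the start, that Ca and Cb come from a catalyst acting on flat fragments, and that no late C–C coupling is needed.

**Alternative 2:** The cut removes the ring D oxygen–Cc bond and the Ca–aryl bond, so that all of ring D comes from resorcinol (1) in the last skeletal step. The precursor A3 is the chromanone ketal already fused to a 2,5-dihydrofuran whose C3=Ca bond is an enone, with Cb spiro-linked to a 2-methoxy-2,3-dihydrobenzofuran. A chiral phosphoric acid ionises the methoxy acetal, a resorcinol oxygen adds to Cc, and the ring carbon para to the other hydroxyl adds 6-exo to Ca. Ketonisation sets C3 and gives A4, three silyl ethers away from the target.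
- Merits: it is the most convergent plan, uses unprotected resorcinol, needs no reduction, and has the shortest endgame of all.
- Weak points: A3 already contains the quaternary centres C2 and Cb, which must be made enantiopure by other means; the catalyst adds only Ca, Cc and C3 under substrate bias. Building A3 is at least as long as the whole chosen route. Ca is next to a quaternary carbon inside a strained ring. Resorcinol can react at C2 or C4, through O or C, and twice. A Brønsted acid meets three prenylphenols and a ketal.
- Comparison: this road is better after the key step. The chosen plan sets against it that the hard quaternary centre Cb is created in the key step, not presupposed.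

**Alternative 3:** The cut removes the Cb–Cc carbon–carbon bond and the oxolane O–C2 bond. The precursor A5 is a nine-membered dibenzo-1,3-dioxonine ketone in which a methylene acetal bridges the ring D and ring E oxygens and Ca carries the CH2–CO–ring B chain. Irradiation causes 1,6-hydrogen transfer from the O–CH2–O carbon to the excited Cb carbonyl and transannular radical recombination, after which the new tertiary hydroxyl closes on the ring B ketone to give lactol A6.
- Merits: a C–C bond is made from an unfunctionalised methylene. Cc appears directly at the acetal level, so there is again no lactone reduction. Both oxygen heterocycles form at once under control of Ca.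
- Weak points: A6 lacks ring A and C4, which must be added by acylating a hindered C3 methylene and then closing the ketal. The nine-membered diaryl methylene acetal is costly to form. The aryl ketone bears oxygen donors, so its lowest triplet is of pi,pi* character and abstracts hydrogen poorly. Three prenyl alkenes and a second aryl ketone offer competing photochemistry. Ca still needs a separate asymmetric step.
- Comparison: this road is better at installing Cc. The chosen plan sets against it a complete carbon skeleton after the key step and a ground-state, catalyst-controlled stereochemical event.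

Key step: step 14

Remark on the chemistry: C2, C3 and Cc are treated as equilibrating centres, and the natural cis-fused arrangement is assumed to be the most stable form of the cage; compounds 25–27 are drawn as the isomers that map onto 28, and C2/C3 epimers (and both Cc anomers) are expected to converge in step 17.
Remark on the chemistry: the sense of induction of the quinine-derived catalyst in step 14 is assigned by analogy; the quinidine-derived pseudo-enantiomer would be used if the opposite sense were found.

## Route

Step 1
Reactants: 1 resorcinol
Product: 2 1,3-bis(methoxymethoxy)benzene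
Conditions: NaH, MOMCl, DMF, 0 °C → rt
Reagents that add atoms: chloromethyl methyl ether, COCCl
Why: Williamson-type O-alkylation of both phenoxides; MOM ethers are chosen because they are strong ortho-directing groups for the next step.

Step 2
Reactants: 2 1,3-bis(methoxymethoxy)benzene; 3 prenyl bromide (1-bromo-3-methylbut-2-ene)
Product: 5 1,3-bis(methoxymethoxy)-2-(3-methylbut-2-en-1-yl)benzene, via aryllithium 4 (not isolated)
Conditions: n-BuLi, THF, 0 °C → rt; CuBr·SMe2 (10 mol %), then 3, −78 °C → rt
Reagents that add atoms: none
Why: Directed ortho-metalation removes the proton flanked by both OMOM groups; copper-mediated allylic substitution of 3 occurs at the unsubstituted terminus and gives the linear prenyl arene.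

Step 3
Reactants: 5 1,3-bis(methoxymethoxy)-2-(3-methylbut-2-en-1-yl)benzene
Product: 6 2-(3-methylbut-2-en-1-yl)benzene-1,3-diol (2-prenylresorcinol)
Conditions: HCl (2 M aq., cat.), MeOH, rt
Reagents that add atoms: none
Why: Acid-catalysed acetal exchange with methanol removes both MOM groups; dilute acid at room temperature and short contact should keep the ortho-prenylphenol from closing to a chroman.

Step 4
Reactants: 6 2-prenylresorcinol; 7 glyoxylic acid (used as monohydrate)
Product: 9 3,6-dihydroxy-7-(3-methylbut-2-en-1-yl)-1-benzofuran-2(3H)-one (racemic), via mandelic acid 8 (not isolated)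
Conditions: NaOH (2 M aq.), rt, N2; HCl to pH 2 at 0 °C, EtOAc extraction; then N,N'-diisopropylcarbodiimide, THF, 0 °C → rt
Reagents that add atoms: none
Why: Base-mediated hydroxyalkylation of the resorcinolate by glyoxylate (the hydroxymandelic acid reaction) can occur only at C4/C6, since C2 is blocked; the carbodiimide then dehydrates 8 to the five-membered aryl lactone, which only the ortho phenol can form. The new stereocentre is racemic and is erased in step 14.

Step 5
Reactants: 9 3,6-dihydroxy-7-prenylbenzofuran-2(3H)-one
Product: 10 6-(tert-butyldimethylsilyloxy)-3-hydroxy-7-(3-methylbut-2-en-1-yl)-1-benzofuran-2(3H)-one (racemic)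
Conditions: TBSCl (1.05 equiv), imidazole, CH2Cl2, 0 °C
Reagents that add atoms: tert-butyldimethylsilyl chloride, CC(C)(C)[Si](C)(C)Cl
Why: Chemoselective silylation: the phenol is more acidic and far less hindered than the secondary alpha-hydroxy-lactone OH, so one equivalent at 0 °C should cap only the phenol and leave the 3-OH free for step 14.

Step 6
Reactants: 11 2,4-dihydroxyacetophenone; 12 2-methylbut-3-en-2-ol
Product: 13 1-[2,4-dihydroxy-5-(3-methylbut-2-en-1-yl)phenyl]ethan-1-one
Conditions: BF3·OEt2 (cat.), dioxane, rt
Reagents that add atoms: none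
Why: Friedel–Crafts prenylation by the dimethylallyl cation formed from the tertiary allylic alcohol; C5 (para to the chelated 2-OH, ortho to 4-OH) is the most accessible nucleophilic position, the 3-prenyl isomer and chromans are removed by chromatography, and a modest yield is accepted for a one-step entry.

Step 7
Reactants: 13 1-[2,4-dihydroxy-5-prenylphenyl]ethan-1-one
Product: 14 1-[2,4-bis(tert-butyldimethylsilyloxy)-5-(3-methylbut-2-en-1-yl)phenyl]ethan-1-one
Conditions: TBSCl (2.5 equiv), imidazole, DMAP (cat.), DMF, 40 °C
Reagents that add atoms: tert-butyldimethylsilyl chloride, CC(C)(C)[Si](C)(C)Cl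
Why: Silylation of both phenols; the hydrogen-bonded 2-OH reacts slowly and needs DMAP and gentle warming.

Step 8
Reactants: 15 methyl 4-hydroxybenzoate; 3 prenyl bromide
Product: 16 methyl 4-hydroxy-3-(3-methylbut-2-en-1-yl)benzoate
Conditions: NaH, toluene, 0 °C; then 3, rt → 60 °C
Reagents that add atoms: none
Why: ortho-C-Alkylation of a sodium phenoxide in a non-polar solvent, where the tight ion pair shields oxygen and steers the allyl halide to the ring carbon; the O-prenyl ether is a separable by-product.

Step 9
Reactants: 16 methyl 4-hydroxy-3-prenylbenzoate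
Product: 17 4-hydroxy-3-(3-methylbut-2-en-1-yl)benzoic acid
Conditions: NaOH, MeOH/H2O, 60 °C; then HCl (1 M) to pH 3, 0 °C
Reagents that add atoms: sodium hydroxide, [Na+].[OH-]
Why: Saponification of the methyl ester; cold, dilute acidification spares the prenylphenol.

Step 10
Reactants: 17 4-hydroxy-3-prenylbenzoic acid
Product: 18 tert-butyldimethylsilyl 4-(tert-butyldimethylsilyloxy)-3-(3-methylbut-2-en-1-yl)benzoate
Conditions: TBSCl (2.4 equiv), imidazole, DMF, rt
Reagents that add atoms: tert-butyldimethylsilyl chloride, CC(C)(C)[Si](C)(C)Cl
Why: Phenol and acid are silylated in one operation; the silyl ester is the substrate for neutral acid chloride formation.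

Step 11
Reactants: 18 silyl ester of ring B; 14 ring A methyl ketone
Product: 20 1-[2,4-bis(tert-butyldimethylsilyloxy)-5-prenylphenyl]-3-[4-(tert-butyldimethylsilyloxy)-3-prenylphenyl]propane-1,3-dione, via acid chloride 19 (not isolated)
Conditions: (COCl)2, DMF (cat.), CH2Cl2, 0 °C → rt, evaporate; then 14, MgBr2·OEt2, i-Pr2NEt, CH2Cl2, rt
Reagents that add atoms: none
Why: Oxalyl chloride/DMF converts the silyl ester into the acid chloride without liberating HCl, which protects the prenyl group. The crossed Claisen condensation then runs by soft enolisation (magnesium enolate of 14), which releases no alkoxide that could desilylate, avoids a free lithium enolate beside the ortho-silyloxy group (silyl migration) and holds the product as its magnesium diketonate against double acylation.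

Step 12
Reactants: 21 2,4-dihydroxybenzaldehyde
Product: 22 2,4-bis(tert-butyldimethylsilyloxy)benzaldehyde
Conditions: TBSCl (2.4 equiv), imidazole, DMF, rt
Reagents that add atoms: tert-butyldimethylsilyl chloride, CC(C)(C)[Si](C)(C)Cl
Why: Routine silylation of both phenols of a resorcylaldehyde.

Step 13
Reactants: 20 rings A/B 1,3-diketone; 22 ring D aldehyde
Product: 23 (Z)-2-[2,4-bis(tert-butyldimethylsilyloxy)benzylidene]-1-[2,4-bis(tert-butyldimethylsilyloxy)-5-prenylphenyl]-3-[4-(tert-butyldimethylsilyloxy)-3-prenylphenyl]propane-1,3-dione
Conditions: piperidine (20 mol %), AcOH (20 mol %), toluene, 90 °C, Dean–Stark trap with 4 Å MS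
Reagents that add atoms: none
Why: Knoevenagel condensation through the piperidinium iminium ion of the aldehyde, driven by removal of water; the Z isomer is drawn, but either geometric isomer offers the same two faces at Ca and should serve in step 14.

Step 14
Reactants: 10 racemic hydroxy-lactone (1.2 equiv); 23 arylidene diketone
Product: 25 oxolane hemiketal spiro-fused at Cb to the ring E lactone (hexakis-TBS ether; C2 R; C3 S; Ca R; Cb S), via open-chain Michael adduct 24 (not isolated)
Conditions: quinine-derived squaramide 3-{[3,5-bis(trifluoromethyl)phenyl]amino}-4-{[(8α,9S)-6′-methoxycinchonan-9-yl]amino}cyclobut-3-ene-1,2-dione (10 mol %), CH2Cl2, 4 Å MS, −20 °C → rt, argon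
Reagents that add atoms: none
Why: Proposed new method: the quinuclidine nitrogen of the catalyst deprotonates racemic 10 to its enediolate (an aromatic 2-oxidobenzofuran, so both enantiomers of 10 converge) while the squaramide N–H bonds hold a carbonyl of 23; the ion pair delivers Cb to the arylidene carbon Ca (Michael addition) to give 24, whose tertiary hydroxyl then adds to the ring B ketone to give hemiketal 25. The closest known reaction types are the amine–squaramide-catalysed Michael additions of 3-substituted benzofuran-2(3H)-ones to enones and the Michael/hemiketalisation cascades of 3-hydroxyoxindoles; a 3-hydroxybenzofuranone donor paired with an arylidene 1,3-diketone has not been described. The single ring formed, the oxolane, closes 5-exo-trig by oxygen attack on a carbonyl carbon. Ca and Cb are set together in the C–C bond-forming event under catalyst control: the catalyst-bound face of the arylidene meets one face of the planar enolate, and the open transition state places the ring D aryl anti to the benzo ring of the lactone, which is the required relative configuration. C3 is an exchangeable alpha-carbon and C2 a hemiketal carbon; both settle by equilibration and are corrected, if need be, in step 17. The selectivities needed are C- over O-alkylation of the enediolate (secured by the soft, aromatic enolate carbon), hemiketal formation on the ring B ketone and not the ring A ketone (the latter is flanked by an ortho-silyloxy group and is the more electron-rich carbonyl), and suppression of the retro-Michael reaction (the hemiketal removes the free diketone). Argon is needed because the enediolate is oxygen-sensitive.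

Step 15
Reactants: 25 hemiketal lactone
Product: 26 hemiketal lactol (hexakis-TBS ether; Cc as anomeric mixture)
Conditions: (i-Bu)2AlH (2.2 equiv), CH2Cl2, −78 °C; aq. potassium sodium tartrate
Reagents that add atoms: none
Why: Half-reduction of a lactone to the lactol through the aluminium hemiacetal, which is stable at −78 °C; the first equivalent is consumed by the hemiketal OH. The strained aryl ester is the most electrophilic carbonyl, whereas the C4 ketone is a doubly donor-substituted aryl ketone shielded by its ortho-OTBS group and the flanking oxolane substituents; the new Cc centre forms as an anomeric mixture, which is of no consequence.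

Step 16
Reactants: 26 hemiketal lactol
Product: 27 hexaphenol hemiketal lactol (mixture of anomers and ring–chain tautomers, used crude)
Conditions: Bu4NF (7 equiv), AcOH (7 equiv), THF, 0 °C
Reagents that add atoms: none
Why: Fluoride cleaves all six aryl silyl ethers; acetic acid buffers the phenoxides so that the beta-oxygenated ketone and the lactol never meet basic fluoride.

Step 17
Reactants: 27 hexaphenol hemiketal lactol
Product: 28 CNP0152008.3 (C2 R; C3 S; Ca R; Cb S; Cc S)
Conditions: pyridinium p-toluenesulfonate (0.2 equiv), 4 Å MS, CH2Cl2/THF 4:1, rt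
Reagents that add atoms: none
Why: Twofold acid-catalysed dehydrative acetalisation: the C2 hemiketal ionises to an oxocarbenium ion stabilised by the oxolane oxygen and ring B and is captured by the ring A phenol (chromanone ring), and the Cc lactol is captured by the ring D phenol (pyran ring). Each new ring can only be cis-fused, so Cc follows Cb and C2 follows C3, and C3 equilibrates through the ring-opened 1,3-diketone until the cage is locked; the pyridinium salt is expected to be too weak an acid to cyclise the prenylphenols.

## Compound list

1 | resorcinol | Oc1cccc(O)c1 | starting material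
2 | 1,3-bis(methoxymethoxy)benzene | COCOc1cccc(OCOC)c1 | intermediate
3 | prenyl bromide (1-bromo-3-methylbut-2-ene) | CC(C)=CCBr | starting material
4 | 2-lithio-1,3-bis(methoxymethoxy)benzene | COCOc1cccc(OCOC)c1[Li] | intermediate
5 | 1,3-bis(methoxymethoxy)-2-(3-methylbut-2-en-1-yl)benzene | COCOc1cccc(OCOC)c1CC=C(C)C | intermediate
6 | 2-(3-methylbut-2-en-1-yl)benzene-1,3-diol | CC(C)=CCc1c(O)cccc1O | intermediate
7 | glyoxylic acid | O=CC(=O)O | starting material
8 | 2-[2,4-dihydroxy-3-(3-methylbut-2-en-1-yl)phenyl]-2-hydroxyacetic acid (racemic) | OC(C(=O)O)c1ccc(O)c(CC=C(C)C)c1O | intermediate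
9 | 3,6-dihydroxy-7-(3-methylbut-2-en-1-yl)-1-benzofuran-2(3H)-one (racemic) | O=C1Oc2c(CC=C(C)C)c(O)ccc2C1O | intermediate
10 | 6-(tert-butyldimethylsilyloxy)-3-hydroxy-7-(3-methylbut-2-en-1-yl)-1-benzofuran-2(3H)-one (racemic) | O=C1Oc2c(CC=C(C)C)c(O[Si](C)(C)C(C)(C)C)ccc2C1O | intermediate
11 | 2,4-dihydroxyacetophenone | CC(=O)c1ccc(O)cc1O | starting material
12 | 2-methylbut-3-en-2-ol | C=CC(C)(C)O | starting material
13 | 1-[2,4-dihydroxy-5-(3-methylbut-2-en-1-yl)phenyl]ethan-1-one | CC(=O)c1cc(CC=C(C)C)c(O)cc1O | intermediate
14 | 1-[2,4-bis(tert-butyldimethylsilyloxy)-5-(3-methylbut-2-en-1-yl)phenyl]ethan-1-one | CC(=O)c1cc(CC=C(C)C)c(O[Si](C)(C)C(C)(C)C)cc1O[Si](C)(C)C(C)(C)C | intermediate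
15 | methyl 4-hydroxybenzoate | COC(=O)c1ccc(O)cc1 | starting material
16 | methyl 4-hydroxy-3-(3-methylbut-2-en-1-yl)benzoate | COC(=O)c1ccc(O)c(CC=C(C)C)c1 | intermediate
17 | 4-hydroxy-3-(3-methylbut-2-en-1-yl)benzoic acid | OC(=O)c1ccc(O)c(CC=C(C)C)c1 | intermediate
18 | tert-butyldimethylsilyl 4-(tert-butyldimethylsilyloxy)-3-(3-methylbut-2-en-1-yl)benzoate | CC(C)=CCc1cc(C(=O)O[Si](C)(C)C(C)(C)C)ccc1O[Si](C)(C)C(C)(C)C | intermediate
19 | 4-(tert-butyldimethylsilyloxy)-3-(3-methylbut-2-en-1-yl)benzoyl chloride | CC(C)=CCc1cc(C(Cl)=O)ccc1O[Si](C)(C)C(C)(C)C | intermediate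
20 | 1-[2,4-bis(tert-butyldimethylsilyloxy)-5-prenylphenyl]-3-[4-(tert-butyldimethylsilyloxy)-3-prenylphenyl]propane-1,3-dione | O=C(CC(=O)c1cc(CC=C(C)C)c(O[Si](C)(C)C(C)(C)C)cc1O[Si](C)(C)C(C)(C)C)c1ccc(O[Si](C)(C)C(C)(C)C)c(CC=C(C)C)c1 | intermediate
21 | 2,4-dihydroxybenzaldehyde | O=Cc1ccc(O)cc1O | starting material
22 | 2,4-bis(tert-butyldimethylsilyloxy)benzaldehyde | O=Cc1ccc(O[Si](C)(C)C(C)(C)C)cc1O[Si](C)(C)C(C)(C)C | intermediate
23 | (Z)-2-[2,4-bis(tert-butyldimethylsilyloxy)benzylidene]-1-[2,4-bis(tert-butyldimethylsilyloxy)-5-prenylphenyl]-3-[4-(tert-butyldimethylsilyloxy)-3-prenylphenyl]propane-1,3-dione (ring A aroyl cis to ring D aryl) | O=C(c1ccc(O[Si](C)(C)C(C)(C)C)c(CC=C(C)C)c1)/C(=C/c1ccc(O[Si](C)(C)C(C)(C)C)cc1O[Si](C)(C)C(C)(C)C)C(=O)c1cc(CC=C(C)C)c(O[Si](C)(C)C(C)(C)C)cc1O[Si](C)(C)C(C)(C)C | intermediate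
24 | open-chain Michael adduct: 3-hydroxybenzofuranone joined through Cb (S) to Ca (R), which carries the ring D aryl and the C3 methine of the diaroylmethane (C3 epimerising) | O=C(c1ccc(O[Si](C)(C)C(C)(C)C)c(CC=C(C)C)c1)C(C(=O)c1cc(CC=C(C)C)c(O[Si](C)(C)C(C)(C)C)cc1O[Si](C)(C)C(C)(C)C)[C@H](c1ccc(O[Si](C)(C)C(C)(C)C)cc1O[Si](C)(C)C(C)(C)C)[C@@]1(O)C(=O)Oc2c(CC=C(C)C)c(O[Si](C)(C)C(C)(C)C)ccc21 | intermediate
25 | 6-(TBSO)-7-prenyl-spiro[1-benzofuran-3(2H),2′-oxolan]-2-one with, on the oxolane, 2,4-bis(TBSO)phenyl (ring D) at C3′ (= Ca, R), 2,4-bis(TBSO)-5-prenylbenzoyl (ring A) at C4′ (= C3, S), and OH plus 4-(TBSO)-3-prenylphenyl (ring B) at C5′ (= C2, R); spiro carbon Cb S; ring D cis to the aroyl group and to the lactone carbonyl, ring B trans to the aroyl group | CC(C)=CCc1cc([C@]2(O)O[C@@]3(C(=O)Oc4c(CC=C(C)C)c(O[Si](C)(C)C(C)(C)C)ccc43)[C@@H](c3ccc(O[Si](C)(C)C(C)(C)C)cc3O[Si](C)(C)C(C)(C)C)[C@H]2C(=O)c2cc(CC=C(C)C)c(O[Si](C)(C)C(C)(C)C)cc2O[Si](C)(C)C(C)(C)C)ccc1O[Si](C)(C)C(C)(C)C | intermediate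
26 | lactol of 25: lactone carbonyl Cc reduced to CH(OH) (both anomers), all else as in 25 | CC(C)=CCc1cc([C@]2(O)O[C@@]3(C(O)Oc4c(CC=C(C)C)c(O[Si](C)(C)C(C)(C)C)ccc43)[C@@H](c3ccc(O[Si](C)(C)C(C)(C)C)cc3O[Si](C)(C)C(C)(C)C)[C@H]2C(=O)c2cc(CC=C(C)C)c(O[Si](C)(C)C(C)(C)C)cc2O[Si](C)(C)C(C)(C)C)ccc1O[Si](C)(C)C(C)(C)C | intermediate
27 | hexaphenol corresponding to 26 (all six silyl groups removed; hemiketal at C2, lactol at Cc) | CC(C)=CCc1cc([C@]2(O)O[C@@]3(C(O)Oc4c(CC=C(C)C)c(O)ccc43)[C@@H](c3ccc(O)cc3O)[C@H]2C(=O)c2cc(CC=C(C)C)c(O)cc2O)ccc1O | intermediate
28 | CNP0152008.3: 7-hydroxy-6-prenylchroman-4-one whose C2 (R) is a ketal carrying 4-hydroxy-3-prenylphenyl (ring B) and the oxolane oxygen; oxolane cis-fused at C2–C3 (C3 S); Ca (R) and Cb (S) shared with the 7-hydroxychromane of ring D; Cb and acetal Cc (S) shared with the 6-hydroxy-7-prenyl-2,3-dihydrobenzofuran of ring E; all ring fusions cis | CC(C)=CCc1cc([C@@]23Oc4cc(O)c(CC=C(C)C)cc4C(=O)[C@@H]2[C@@H]2c4ccc(O)cc4O[C@H]4Oc5c(ccc(O)c5CC=C(C)C)[C@]42O3)ccc1O | target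

## Step count and least certain steps

Total: 17 steps. Longest linear sequence: 9 steps (steps 1–5, 14–17 from resorcinol; equally steps 8–11, 13–17 from methyl 4-hydroxybenzoate).

**Step 14 (key step, new method).** Several processes could go wrong:
- reversible conjugate addition that erodes facial selectivity;
- a mismatched pairing of enolate and arylidene faces, giving the wrong relative configuration at Ca/Cb;
- acyl transfer from the activated aryl lactone to the diketone enol in place of hemiketalisation;
- hemiketalisation on the ring A ketone;
- air oxidation of the enediolate.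

The causes are that both partners are hindered, the adduct is a stabilised diketone, and the lactone is an active ester. Fallback by known chemistry: setting out from 10 and 23, the same two bonds are made without asymmetric induction by a simple tertiary amine (Et3N, CH2Cl2, rt). This is the general base-mediated Michael addition of C–H acidic lactones to alkylidene 1,3-dicarbonyls and gives racemic hemiketal F1. The enantiomers are separated by preparative chromatography on a polysaccharide chiral stationary phase, and the matching enantiomer rejoins the route at 25.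

**Step 15.** Hydride may be delivered to the C4 ketone, the aluminium hemiketal alkoxide may open and expose the ring B ketone, or the lactol may be over-reduced. The ketone and the lactone are both hindered, and their rates are not known to differ enough. Fallback: setting out from 25, both carbonyls are reduced on purpose with excess (i-Bu)2AlH at −78 °C to lactol carbinol F2. Only the benzylic alcohol is then re-oxidised with activated MnO2 (CH2Cl2, rt), which leaves the non-benzylic lactol and the prenyl groups alone and returns to 26.

**Step 17.** Loss of the C3 proton from the C2 oxocarbenium ion (elimination to a conjugated enol ether) may outrun capture by the chelated ring A phenol. Ionisation at Cc beside the oxygenated quaternary carbon may be slow, and forcing conditions may close a prenyl group onto its neighbouring phenol. Fallback: setting out from 27, the elimination is accepted. Acid treatment gives dihydrofuran enone F3, in which the Cc acetal is already closed. Ring C is then closed by base-mediated oxa-Michael addition of the ring A phenoxide (NaOAc, EtOH, 60 °C, the classical 2′-hydroxychalcone to flavanone isomerisation), which forms O1–C2, sets C2/C3 by equilibration and returns to 28.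

**Step 13.** Condensation of an electron-rich, ortho-substituted aldehyde with a hindered diaryl diketone may be slow, and the ortho-silyloxy groups may be desilylated by the amine on long heating. Fallback: setting out from 22, the aldehyde is pre-activated as N-tosyl imine F4 (TsNH2, Ti(OEt)4, CH2Cl2, 40 °C). Diketone 20 adds under catalytic Et3N (Mannich addition) to give sulfonamide F5, and warming with Et3N eliminates toluenesulfonamide (E1cB) to return to 23.

**Step 6.** Regiocontrol of the Friedel–Crafts prenylation may be poor (attack at C3 as well as C5, O-alkylation, acid-induced chroman closure), with low conversion. Fallback: setting out from 11, bromination at C5 (N-bromosuccinimide, MeCN, 0 °C) gives bromoketone F6. Bis-silylation (TBSCl, imidazole, DMAP, DMF) gives bromide F7, and Stille coupling with tributyl(3-methylbut-2-en-1-yl)stannane (Pd(PPh3)4, DMF, 90 °C) returns to 14.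

## Further compounds

F1 | step 14 | racemic hemiketal lactone (racemate of 25, one enantiomer drawn) | CC(C)=CCc1cc([C@]2(O)O[C@@]3(C(=O)Oc4c(CC=C(C)C)c(O[Si](C)(C)C(C)(C)C)ccc43)[C@@H](c3ccc(O[Si](C)(C)C(C)(C)C)cc3O[Si](C)(C)C(C)(C)C)[C@H]2C(=O)c2cc(CC=C(C)C)c(O[Si](C)(C)C(C)(C)C)cc2O[Si](C)(C)C(C)(C)C)ccc1O[Si](C)(C)C(C)(C)C
F2 | step 15 | lactol carbinol (26 with the C4 ketone reduced to CH(OH), epimers at C4 and Cc) | CC(C)=CCc1cc([C@]2(O)O[C@@]3(C(O)Oc4c(CC=C(C)C)c(O[Si](C)(C)C(C)(C)C)ccc43)[C@@H](c3ccc(O[Si](C)(C)C(C)(C)C)cc3O[Si](C)(C)C(C)(C)C)[C@H]2C(O)c2cc(CC=C(C)C)c(O[Si](C)(C)C(C)(C)C)cc2O[Si](C)(C)C(C)(C)C)ccc1O[Si](C)(C)C(C)(C)C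
F3 | step 17 | dihydrofuran enone with closed Cc acetal (C2=C3 enol ether, ring A phenol free) | CC(C)=CCc1cc(C2=C(C(=O)c3cc(CC=C(C)C)c(O)cc3O)[C@@H]3c4ccc(O)cc4O[C@H]4Oc5c(ccc(O)c5CC=C(C)C)[C@]43O2)ccc1O
F4 | step 13 | (E)-N-[2,4-bis(tert-butyldimethylsilyloxy)benzylidene]-4-methylbenzenesulfonamide | Cc1ccc(S(=O)(=O)/N=C/c2ccc(O[Si](C)(C)C(C)(C)C)cc2O[Si](C)(C)C(C)(C)C)cc1
F5 | step 13 | Mannich adduct of 20 and F4 (2-[aryl(tosylamino)methyl]-1,3-diketone, diastereomers) | O=C(c1ccc(O[Si](C)(C)C(C)(C)C)c(CC=C(C)C)c1)C(C(NS(=O)(=O)c1ccc(C)cc1)c1ccc(O[Si](C)(C)C(C)(C)C)cc1O[Si](C)(C)C(C)(C)C)C(=O)c1cc(CC=C(C)C)c(O[Si](C)(C)C(C)(C)C)cc1O[Si](C)(C)C(C)(C)C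
F6 | step 6 | 1-(5-bromo-2,4-dihydroxyphenyl)ethan-1-one | CC(=O)c1cc(Br)c(O)cc1O
F7 | step 6 | 1-[5-bromo-2,4-bis(tert-butyldimethylsilyloxy)phenyl]ethan-1-one | CC(=O)c1cc(Br)c(O[Si](C)(C)C(C)(C)C)cc1O[Si](C)(C)C(C)(C)C
A1 | alternative 1 | 3-[(benzofuran-3-yl)(2-hydroxyaryl)methyl]flavone as tribromide tetrakis-TBS ether | Brc1cc(-c2oc3cc(O[Si](C)(C)C(C)(C)C)c(Br)cc3c(=O)c2[C@H](c2ccc(O[Si](C)(C)C(C)(C)C)cc2O)c2coc3c(Br)c(O[Si](C)(C)C(C)(C)C)ccc23)ccc1O[Si](C)(C)C(C)(C)C
A2 | alternative 1 | hexacyclic core as tribromide tetrakis-TBS ether | Brc1cc([C@@]23Oc4cc(O[Si](C)(C)C(C)(C)C)c(Br)cc4C(=O)[C@@H]2[C@@H]2c4ccc(O[Si](C)(C)C(C)(C)C)cc4O[C@H]4Oc5c(ccc(O[Si](C)(C)C(C)(C)C)c5Br)[C@]42O3)ccc1O[Si](C)(C)C(C)(C)C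
A3 | alternative 2 | chromanone ketal fused to a 2,5-dihydrofuran enone, spiro-linked at Cb to a 2-methoxy-2,3-dihydrobenzofuran (tris-TBS ether, Cc anomers) | CC(C)=CCc1cc([C@@]23Oc4cc(O[Si](C)(C)C(C)(C)C)c(CC=C(C)C)cc4C(=O)C2=C[C@@]2(O3)C(OC)Oc3c(CC=C(C)C)c(O[Si](C)(C)C(C)(C)C)ccc32)ccc1O[Si](C)(C)C(C)(C)C
A4 | alternative 2 | target as tris-TBS ether with the ring D phenol free | CC(C)=CCc1cc([C@@]23Oc4cc(O[Si](C)(C)C(C)(C)C)c(CC=C(C)C)cc4C(=O)[C@@H]2[C@@H]2c4ccc(O)cc4O[C@H]4Oc5c(ccc(O[Si](C)(C)C(C)(C)C)c5CC=C(C)C)[C@]42O3)ccc1O[Si](C)(C)C(C)(C)C
A5 | alternative 3 | nine-membered dibenzo-1,3-dioxonine ketone carrying the CH2–CO–ring B chain on Ca | O=C(C[C@@H]1c2ccc(O[Si](C)(C)C(C)(C)C)cc2OCOc2c(CC=C(C)C)c(O[Si](C)(C)C(C)(C)C)ccc2C1=O)c1ccc(O[Si](C)(C)C(C)(C)C)c(CC=C(C)C)c1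
A6 | alternative 3 | pentacyclic lactol (cyclic hemiketal at C2) | CC(C)=CCc1cc([C@@]2(O)C[C@@H]3c4ccc(O[Si](C)(C)C(C)(C)C)cc4O[C@H]4Oc5c(ccc(O[Si](C)(C)C(C)(C)C)c5CC=C(C)C)[C@]43O2)ccc1O[Si](C)(C)C(C)(C)C
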